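**Retrosynthetic overview**
- The last skeletal bond is C(=O)–Cα: a ring A 2,6-bis(allyloxy)benzaldehyde adds a ring B 2-arylethylmagnesium bromide; oxidation, deallylation and desilylation finish the dihydrochalcone.
- The ring A aldehyde comes from a phenol by magnesium-directed ortho-formylation. The phenol is made in one step from 3-(allyloxy)cyclobutenone and the prenyl-bearing triisopropylsiloxyalkyne (vinylketene/ynol ether benzannulation forming C2'–C3', C4'–C5' and C1'–C2').
- Feature used: in ring A the oxygens on C2', C4' and C6' alternate with C1' (acyl), C3' (prenyl) and C5' (H). C2'–O maps onto the ketene carbonyl, C3'/C4' onto the siloxyalkyne and C5'/C6'/C1' onto the alkoxycyclobutenone, so the three oxygens emerge as OH, OSi and O-allyl.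
- Ring A is the only ring formed (6π electrocyclisation in the key step). Ring B is bought as 3-bromo-4,5-dihydroxybenzaldehyde and decorated (O-methylation, silylation, Stille prenylation, two-carbon chain).
- The siloxyalkyne comes from ethyl 4-methylpent-3-enoate by ester-to-ynolate homologation, and the cyclobutenone from 3-ethoxycyclobutenone by transetherification.

Key step: step 3

Remark: the target has no stereocentre, so no stereocontrol is needed; the stereocentres that arise on the way are racemic and are erased. 3-Ethoxycyclobut-2-en-1-one, tributyl(3-methylbut-2-enyl)stannane and 3-bromo-4,5-dihydroxybenzaldehyde are taken as purchasable.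

**Route**

Step 1
Reactants: 1 ethyl 4-methylpent-3-enoate; 2 chlorotriisopropylsilane
Product: 5 triisopropyl[(5-methylhex-4-en-1-yn-1-yl)oxy]silane, via lithium dibromoenolate 3 (not isolated), via lithium ynolate 4 (not isolated)
Conditions: CH2Br2, lithium 2,2,6,6-tetramethylpiperidide, THF, –78 °C; 1; LiN(SiMe3)2, then s-BuLi, –78 °C → rt; 2, –78 → 0 °C
Reagents that add atoms: dibromomethane, BrCBr
Why: Kowalski ester homologation: LiCHBr2 adds to the ester carbonyl, loss of ethoxide and deprotonation give dibromoenolate 3, bromine–lithium exchange triggers a Fritsch–Buttenberg–Wiechell-type 1,2-shift of the alkyl group to ynolate 4, and the bulky silyl chloride is known to silylate such ynolates on oxygen.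

Step 2
Reactants: 6 3-ethoxycyclobut-2-en-1-one; 7 prop-2-en-1-ol (allyl alcohol)
Product: 8 3-(prop-2-enyloxy)cyclobut-2-en-1-one
Conditions: 7 (solvent, large excess), camphorsulfonic acid (cat.), rt; Et3N quench, evaporate; repeat once
Reagents that add atoms: none
Why: Acid-catalysed transetherification of a vinylogous ester by addition–elimination at C3, driven by the excess of allyl alcohol and removal of ethanol, at a temperature that keeps the four-membered ring closed.

Step 3
Reactants: 8 3-(prop-2-enyloxy)cyclobut-2-en-1-one; 5 triisopropyl[(5-methylhex-4-en-1-yn-1-yl)oxy]silane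
Product: 13 2-(3-methylbut-2-enyl)-5-(prop-2-enyloxy)-3-(triisopropylsilyloxy)phenol, via vinylketene 9 (not isolated), via vinylcyclobutenone 10 (not isolated), via dienylketene 11 (not isolated), via cyclohexadienone 12 (not isolated)
Conditions: 5 (1.3 equiv), toluene, 80 → 110 °C, slow addition of 8
Reagents that add atoms: none
Why: Proposed new method: thermal 4π electrocyclic opening of 8 should give 3-alkoxy vinylketene 9, whose ketene C=C adds siloxyalkyne 5 in a [2+2] cycloaddition to give 10; 4π opening of 10 to dienylketene 11, 6π electrocyclisation to dienone 12 and tautomerisation then deliver phenol 13. The closest known reaction type is the Danheiser benzannulation of 3-alkyl- and 3-arylcyclobutenones with triisopropylsiloxyalkynes, and the oxygen substituent at C3 is the untested element; it is cross-conjugated to the ketene in 9 and so should not deaden the ketene carbon, and alkoxy-substituted cyclobutenones derived from squarates are known to open thermally. Ring A is closed by the 6π electrocyclisation of 11, which forms C1'–C2' after the [2+2] step has formed C2'–C3' and C4'–C5'. The one selectivity needed is the regiochemistry of the [2+2] step: the nucleophilic, prenyl-bearing carbon of 5 must bond to the electrophilic ketene carbonyl carbon, which the polarisation of the ynol ether secures and which places prenyl between the new hydroxyl and the silyloxy group. No stereocentre remains, the transient one at C4 of 10 being destroyed on ring opening. An excess of 5 and slow addition of 8 should limit capture of 9 by the product phenol, and the temperature stays below that needed for [3,3] shift of the allyl vinyl ether or aryl allyl ether units.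

Step 4
Reactants: 13 2-(3-methylbut-2-enyl)-5-(prop-2-enyloxy)-3-(triisopropylsilyloxy)phenol
Product: 15 2-hydroxy-3-(3-methylbut-2-enyl)-6-(prop-2-enyloxy)-4-(triisopropylsilyloxy)benzaldehyde, via salicyl alcohol 14 (not isolated)
Conditions: MgCl2, Et3N, (CH2O)n, MeCN, 80 °C; aq NH4Cl work-up
Reagents that add atoms: paraformaldehyde (as formaldehyde), C=O
Why: Magnesium-phenoxide-directed ortho-formylation (Casnati–Skattebøl reaction): the chelated phenoxide delivers formaldehyde only to an ortho carbon, the future C1' is the single free ortho position, and salicyl alcohol 14 is oxidised in the flask by hydride transfer to a second formaldehyde.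

Step 5
Reactants: 15 2-hydroxy-3-(3-methylbut-2-enyl)-6-(prop-2-enyloxy)-4-(triisopropylsilyloxy)benzaldehyde
Product: 16 3-(3-methylbut-2-enyl)-2,6-bis(prop-2-enyloxy)-4-(triisopropylsilyloxy)benzaldehyde
Conditions: allyl bromide, K2CO3, acetone, 50 °C
Reagents that add atoms: allyl bromide, C=CCBr
Why: Williamson etherification of the acidic salicylaldehyde hydroxyl, which removes the acidic proton before the Grignard step and costs no extra deprotection because both allyl ethers fall together in step 14.

Step 6
Reactants: 17 3-bromo-4,5-dihydroxybenzaldehyde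
Product: 18 3-bromo-5-hydroxy-4-methoxybenzaldehyde
Conditions: MeI, Li2CO3, DMF, 40 °C
Reagents that add atoms: iodomethane, CI
Why: Selective Williamson methylation: the 4-hydroxyl, para to the formyl group and ortho to bromine, is much the more acidic phenol, so the weak base Li2CO3 should ionise and methylate it alone.

Step 7
Reactants: 18 3-bromo-5-hydroxy-4-methoxybenzaldehyde; 2 chlorotriisopropylsilane
Product: 19 3-bromo-4-methoxy-5-(triisopropylsilyloxy)benzaldehyde
Conditions: imidazole, DMF, rt
Reagents that add atoms: none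
Why: Standard imidazole-mediated silylation of a phenol; the triisopropylsilyl ether tolerates the organometallic steps and is removed together with the ring A silyl ether in step 15.

Step 8
Reactants: 19 3-bromo-4-methoxy-5-(triisopropylsilyloxy)benzaldehyde; 20 tributyl(3-methylbut-2-enyl)stannane
Product: 21 4-methoxy-3-(3-methylbut-2-enyl)-5-(triisopropylsilyloxy)benzaldehyde
Conditions: Pd(PPh3)4 (cat.), DMF, 90 °C
Reagents that add atoms: none
Why: Stille cross-coupling: zerovalent palladium inserts into the C–Br bond, and reductive elimination from the allylpalladium intermediate at its less hindered terminus should give the linear prenyl arene.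

Step 9
Reactants: 21 4-methoxy-3-(3-methylbut-2-enyl)-5-(triisopropylsilyloxy)benzaldehyde
Product: 22 [5-ethenyl-2-methoxy-3-(3-methylbut-2-enyl)phenoxy]triisopropylsilane
Conditions: Ph3PCH3Br, NaN(SiMe3)2, THF, 0 °C → rt
Reagents that add atoms: methyltriphenylphosphonium bromide, C[P+](c1ccccc1)(c1ccccc1)c1ccccc1.[Br-]
Why: Wittig methylenation of the aryl aldehyde with the non-stabilised ylide.

Step 10
Reactants: 22 [5-ethenyl-2-methoxy-3-(3-methylbut-2-enyl)phenoxy]triisopropylsilane
Product: 24 2-[4-methoxy-3-(3-methylbut-2-enyl)-5-(triisopropylsilyloxy)phenyl]ethanol, via alkylborane 23 (not isolated)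
Conditions: 9-BBN, THF, 0 °C → rt; H2O2, aq NaOAc, 0 °C → rt
Reagents that add atoms: hydrogen peroxide, OO
Why: Hydroboration–oxidation: 9-BBN adds in the anti-Markovnikov sense to the monosubstituted styrene much faster than to the trisubstituted prenyl alkene, and the buffered peroxide oxidation spares the aryl silyl ether.

Step 11
Reactants: 24 2-[4-methoxy-3-(3-methylbut-2-enyl)-5-(triisopropylsilyloxy)phenyl]ethanol
Product: 25 [5-(2-bromoethyl)-2-methoxy-3-(3-methylbut-2-enyl)phenoxy]triisopropylsilane
Conditions: CBr4, PPh3, CH2Cl2, 0 °C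
Reagents that add atoms: tetrabromomethane, BrC(Br)(Br)Br
Why: Appel reaction: bromide displaces the alkoxyphosphonium group at the primary carbon under neutral conditions that leave the silyl ether and the prenyl group untouched.

Step 12
Reactants: 25 [5-(2-bromoethyl)-2-methoxy-3-(3-methylbut-2-enyl)phenoxy]triisopropylsilane; 16 3-(3-methylbut-2-enyl)-2,6-bis(prop-2-enyloxy)-4-(triisopropylsilyloxy)benzaldehyde
Product: 27 1-[3-(3-methylbut-2-enyl)-2,6-bis(prop-2-enyloxy)-4-(triisopropylsilyloxy)phenyl]-3-[4-methoxy-3-(3-methylbut-2-enyl)-5-(triisopropylsilyloxy)phenyl]propan-1-ol (racemic), via Grignard reagent 26 (not isolated)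
Conditions: Mg, THF, 40 °C; then 16, 0 °C → rt; aq NH4Cl
Reagents that add atoms: none
Why: Grignard formation from the primary bromide and 1,2-addition to the aldehyde, which now carries no acidic proton; the carbinol centre forms as a racemate and is removed in step 13.

Step 13
Reactants: 27 the racemic carbinol
Product: 28 1-[3-(3-methylbut-2-enyl)-2,6-bis(prop-2-enyloxy)-4-(triisopropylsilyloxy)phenyl]-3-[4-methoxy-3-(3-methylbut-2-enyl)-5-(triisopropylsilyloxy)phenyl]propan-1-one
Conditions: Dess–Martin periodinane, NaHCO3, CH2Cl2, 0 °C → rt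
Reagents that add atoms: none
Why: Dess–Martin oxidation of the secondary benzylic alcohol under buffered conditions that avoid ionisation of the electron-rich benzylic position.

Step 14
Reactants: 28 the bis(allyl) bis(silyl) ketone
Product: 29 1-[2,6-dihydroxy-3-(3-methylbut-2-enyl)-4-(triisopropylsilyloxy)phenyl]-3-[4-methoxy-3-(3-methylbut-2-enyl)-5-(triisopropylsilyloxy)phenyl]propan-1-one
Conditions: Pd(PPh3)4 (cat.), morpholine, THF, rt
Reagents that add atoms: none
Why: Tsuji–Trost-type deallylation: zerovalent palladium ionises the two aryl allyl ethers to allylpalladium complexes that morpholine traps, while the carbon-bound prenyl groups cannot ionise.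

Step 15
Reactants: 29 the bis(silyl) dihydrochalcone
Product: 30 3,2',4',6'-tetrahydroxy-4-methoxy-3',5-diprenyldihydrochalcone
Conditions: Bu4NF, AcOH, THF, 0 °C
Reagents that add atoms: none
Why: Fluoride-induced cleavage of both aryl silyl ethers, buffered with acetic acid so that the polyphenolic ketone is not exposed to strong base.

**Compound list**
1 | ethyl 4-methylpent-3-enoate | CCOC(=O)CC=C(C)C | starting material
2 | chlorotriisopropylsilane | CC(C)[Si](Cl)(C(C)C)C(C)C | starting material
3 | lithium 1,1-dibromo-5-methylhexa-1,4-dien-2-olate | [Li]OC(CC=C(C)C)=C(Br)Br | intermediate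
4 | lithium 5-methylhex-4-en-1-yn-1-olate | [Li]OC#CCC=C(C)C | intermediate
5 | triisopropyl[(5-methylhex-4-en-1-yn-1-yl)oxy]silane | CC(C)=CCC#CO[Si](C(C)C)(C(C)C)C(C)C | intermediate
6 | 3-ethoxycyclobut-2-en-1-one | CCOC1=CC(=O)C1 | starting material
7 | prop-2-en-1-ol (allyl alcohol) | C=CCO | starting material
8 | 3-(prop-2-enyloxy)cyclobut-2-en-1-one | C=CCOC1=CC(=O)C1 | intermediate
9 | 3-(prop-2-enyloxy)buta-1,3-dien-1-one | O=C=CC(=C)OCC=C | intermediate
10 | 2-(3-methylbut-2-enyl)-4-[1-(prop-2-enyloxy)ethenyl]-3-(triisopropylsilyloxy)cyclobut-2-en-1-one (racemic) | O=C1C(CC=C(C)C)=C(O[Si](C(C)C)(C(C)C)C(C)C)C1C(=C)OCC=C | intermediate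
11 | (3E)-2-(3-methylbut-2-enyl)-5-(prop-2-enyloxy)-3-(triisopropylsilyloxy)hexa-1,3,5-trien-1-one | O=C=C(CC=C(C)C)/C(O[Si](C(C)C)(C(C)C)C(C)C)=C\C(=C)OCC=C | intermediate
12 | 2-(3-methylbut-2-enyl)-5-(prop-2-enyloxy)-3-(triisopropylsilyloxy)cyclohexa-2,4-dien-1-one | O=C1CC(OCC=C)=CC(O[Si](C(C)C)(C(C)C)C(C)C)=C1CC=C(C)C | intermediate
13 | 2-(3-methylbut-2-enyl)-5-(prop-2-enyloxy)-3-(triisopropylsilyloxy)phenol | Oc1cc(OCC=C)cc(O[Si](C(C)C)(C(C)C)C(C)C)c1CC=C(C)C | intermediate
14 | 2-(hydroxymethyl)-6-(3-methylbut-2-enyl)-3-(prop-2-enyloxy)-5-(triisopropylsilyloxy)phenol | OCc1c(O)c(CC=C(C)C)c(O[Si](C(C)C)(C(C)C)C(C)C)cc1OCC=C | intermediate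
15 | 2-hydroxy-3-(3-methylbut-2-enyl)-6-(prop-2-enyloxy)-4-(triisopropylsilyloxy)benzaldehyde | O=Cc1c(O)c(CC=C(C)C)c(O[Si](C(C)C)(C(C)C)C(C)C)cc1OCC=C | intermediate
16 | 3-(3-methylbut-2-enyl)-2,6-bis(prop-2-enyloxy)-4-(triisopropylsilyloxy)benzaldehyde | O=Cc1c(OCC=C)c(CC=C(C)C)c(O[Si](C(C)C)(C(C)C)C(C)C)cc1OCC=C | intermediate
17 | 3-bromo-4,5-dihydroxybenzaldehyde | O=Cc1cc(O)c(O)c(Br)c1 | starting material
18 | 3-bromo-5-hydroxy-4-methoxybenzaldehyde | COc1c(O)cc(C=O)cc1Br | intermediate
19 | 3-bromo-4-methoxy-5-(triisopropylsilyloxy)benzaldehyde | COc1c(O[Si](C(C)C)(C(C)C)C(C)C)cc(C=O)cc1Br | intermediate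
20 | tributyl(3-methylbut-2-enyl)stannane | CCCC[Sn](CCCC)(CCCC)CC=C(C)C | starting material
21 | 4-methoxy-3-(3-methylbut-2-enyl)-5-(triisopropylsilyloxy)benzaldehyde | COc1c(O[Si](C(C)C)(C(C)C)C(C)C)cc(C=O)cc1CC=C(C)C | intermediate
22 | [5-ethenyl-2-methoxy-3-(3-methylbut-2-enyl)phenoxy]triisopropylsilane | COc1c(O[Si](C(C)C)(C(C)C)C(C)C)cc(C=C)cc1CC=C(C)C | intermediate
23 | 9-{2-[4-methoxy-3-(3-methylbut-2-enyl)-5-(triisopropylsilyloxy)phenyl]ethyl}-9-borabicyclo[3.3.1]nonane | COc1c(O[Si](C(C)C)(C(C)C)C(C)C)cc(CCB2C3CCCC2CCC3)cc1CC=C(C)C | intermediate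
24 | 2-[4-methoxy-3-(3-methylbut-2-enyl)-5-(triisopropylsilyloxy)phenyl]ethanol | COc1c(O[Si](C(C)C)(C(C)C)C(C)C)cc(CCO)cc1CC=C(C)C | intermediate
25 | [5-(2-bromoethyl)-2-methoxy-3-(3-methylbut-2-enyl)phenoxy]triisopropylsilane | COc1c(O[Si](C(C)C)(C(C)C)C(C)C)cc(CCBr)cc1CC=C(C)C | intermediate
26 | {2-[4-methoxy-3-(3-methylbut-2-enyl)-5-(triisopropylsilyloxy)phenyl]ethyl}magnesium bromide | COc1c(O[Si](C(C)C)(C(C)C)C(C)C)cc(CC[Mg]Br)cc1CC=C(C)C | intermediate
27 | 1-[3-(3-methylbut-2-enyl)-2,6-bis(prop-2-enyloxy)-4-(triisopropylsilyloxy)phenyl]-3-[4-methoxy-3-(3-methylbut-2-enyl)-5-(triisopropylsilyloxy)phenyl]propan-1-ol (racemic) | COc1c(O[Si](C(C)C)(C(C)C)C(C)C)cc(CCC(O)c2c(OCC=C)cc(O[Si](C(C)C)(C(C)C)C(C)C)c(CC=C(C)C)c2OCC=C)cc1CC=C(C)C | intermediate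
28 | 1-[3-(3-methylbut-2-enyl)-2,6-bis(prop-2-enyloxy)-4-(triisopropylsilyloxy)phenyl]-3-[4-methoxy-3-(3-methylbut-2-enyl)-5-(triisopropylsilyloxy)phenyl]propan-1-one | COc1c(O[Si](C(C)C)(C(C)C)C(C)C)cc(CCC(=O)c2c(OCC=C)cc(O[Si](C(C)C)(C(C)C)C(C)C)c(CC=C(C)C)c2OCC=C)cc1CC=C(C)C | intermediate
29 | 1-[2,6-dihydroxy-3-(3-methylbut-2-enyl)-4-(triisopropylsilyloxy)phenyl]-3-[4-methoxy-3-(3-methylbut-2-enyl)-5-(triisopropylsilyloxy)phenyl]propan-1-one | COc1c(O[Si](C(C)C)(C(C)C)C(C)C)cc(CCC(=O)c2c(O)cc(O[Si](C(C)C)(C(C)C)C(C)C)c(CC=C(C)C)c2O)cc1CC=C(C)C | intermediate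
30 | 3,2',4',6'-tetrahydroxy-4-methoxy-3',5-diprenyldihydrochalcone; 1-[2,4,6-trihydroxy-3-(3-methylbut-2-enyl)phenyl]-3-[3-hydroxy-4-methoxy-5-(3-methylbut-2-enyl)phenyl]propan-1-one | COc1c(O)cc(CCC(=O)c2c(O)cc(O)c(CC=C(C)C)c2O)cc1CC=C(C)C | target

**Step count and risk**

Total step count: 15. Longest linear sequence: 10 steps (17 → 30 through steps 6 to 15); the ring A line from 1 runs through 8 steps.

Steps most likely to fail:

1. Step 3 (bears the label). The vinylogous-ester stabilisation of 8 may hold the ring closed until the temperature is high enough for [3,3] shift of its allyl vinyl ether unit. The vinylketene may also be lost to O-acylation of the product phenol or to oligomerisation before the [2+2] step. Fallback (known chemistry, gives up the annulation): ring A is taken from purchased 2,4,6-trihydroxybenzaldehyde F1. Of the numbered compounds the sequence sets out from chlorotriisopropylsilane 2, and it comes back to the route at aldehyde 16. C-Prenylation of F1 (prenyl bromide, DBU, THF) should give 2,4,6-trihydroxy-3-(3-methylbut-2-enyl)benzaldehyde F2. Silylation with 2 and imidazole at the most acidic hydroxyl, the one para to the formyl group and not hydrogen-bonded to it, should give 2,6-dihydroxy-3-(3-methylbut-2-enyl)-4-(triisopropylsilyloxy)benzaldehyde F3. Double O-allylation under the conditions of step 5 then gives 16.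

2. Step 1. The lithium carbenoid may deprotonate the doubly activated α-CH2 of the β,γ-unsaturated ester instead of adding to the carbonyl, with drift of the alkene into conjugation; silylation on carbon instead of oxygen is a second failure mode. Fallback: the ynolate is made by oxidation of an acetylide instead of by carbenoid rearrangement, setting out from ester 1 and coming back at ynolate 4 and then 5. Reduction of 1 with i-Bu2AlH at –78 °C should give 4-methylpent-3-enal F4. Corey–Fuchs olefination (CBr4, PPh3) gives 1,1-dibromo-5-methylhexa-1,4-diene F5. n-BuLi (two equivalents) converts F5 into lithium 5-methylhex-4-en-1-yn-1-ide F6, which is oxidised in the same flask with t-BuOOLi (from t-BuOOH and LiN(SiMe3)2) to ynolate 4. Silylation with 2 as in step 1 gives 5.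

3. Step 8. Allyl transfer from tin may lose regiocontrol (bond formation through the γ-carbon, giving the 1,1-dimethylallyl isomer), and oxidative addition may be slow at the bromide flanked by the methoxy group. Fallback: the prenyl group is introduced by an aryl copper reagent instead of by cross-coupling, setting out from 19 and coming back at 21. Acetalisation of 19 (ethylene glycol, TsOH cat., toluene, water removal) gives 2-[3-bromo-4-methoxy-5-(triisopropylsilyloxy)phenyl]-1,3-dioxolane F7. Bromine–lithium exchange (n-BuLi, THF, –78 °C) gives the aryllithium {5-(1,3-dioxolan-2-yl)-2-methoxy-3-(triisopropylsilyloxy)phenyl}lithium F8. Transmetalation with CuBr·SMe2 and alkylation with prenyl bromide should give 2-[4-methoxy-3-(3-methylbut-2-enyl)-5-(triisopropylsilyloxy)phenyl]-1,3-dioxolane F9. Mild hydrolysis (pyridinium p-toluenesulfonate, acetone–water) returns aldehyde 21.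

**Further compounds**
F1 | step 3 | 2,4,6-trihydroxybenzaldehyde (purchased) | O=Cc1c(O)cc(O)cc1O
F2 | step 3 | 2,4,6-trihydroxy-3-(3-methylbut-2-enyl)benzaldehyde | O=Cc1c(O)cc(O)c(CC=C(C)C)c1O
F3 | step 3 | 2,6-dihydroxy-3-(3-methylbut-2-enyl)-4-(triisopropylsilyloxy)benzaldehyde | O=Cc1c(O)cc(O[Si](C(C)C)(C(C)C)C(C)C)c(CC=C(C)C)c1O
F4 | step 1 | 4-methylpent-3-enal | O=CCC=C(C)C
F5 | step 1 | 1,1-dibromo-5-methylhexa-1,4-diene | BrC(Br)=CCC=C(C)C
F6 | step 1 | lithium 5-methylhex-4-en-1-yn-1-ide | [Li]C#CCC=C(C)C
F7 | step 8 | 2-[3-bromo-4-methoxy-5-(triisopropylsilyloxy)phenyl]-1,3-dioxolane | COc1c(O[Si](C(C)C)(C(C)C)C(C)C)cc(C2OCCO2)cc1Br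
F8 | step 8 | {5-(1,3-dioxolan-2-yl)-2-methoxy-3-(triisopropylsilyloxy)phenyl}lithium | COc1c(O[Si](C(C)C)(C(C)C)C(C)C)cc(C2OCCO2)cc1[Li]
F9 | step 8 | 2-[4-methoxy-3-(3-methylbut-2-enyl)-5-(triisopropylsilyloxy)phenyl]-1,3-dioxolane | COc1c(O[Si](C(C)C)(C(C)C)C(C)C)cc(C2OCCO2)cc1CC=C(C)C
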